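**Retrosynthetic overview**
- C6–OH comes from a C6–CHO group (Dakin oxidation) and C4=O from C4–OH; the aldehyde serves first as SNAr activator and then as the masked phenol.
- The pyran ring is the only ring made (the benzene ring is bought). It is closed at the C8a–O bond by intramolecular SNAr of a tertiary alkoxide on an aryl fluoride para to CHO, so the C2 stereocentre is never a reacting carbon.
- C4–OH and the side-chain tertiary OH both come from one double Markovnikov HAT hydration of a styrene/trisubstituted-alkene diene.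
- The C4–C4a bond comes from a Heck coupling of (R)-linalool (chiral pool: all ten chain carbons and the stereocentre) with 2-bromo-4-fluoro-5-iodobenzaldehyde, itself made by iodination of 2-bromo-4-fluorobenzaldehyde.

Assumption: (R)-(-)-linalool is bought in high enantiomeric purity; the ee of the target equals that of the linalool lot.

**Route**

Step 1
Reactants: 1 2-bromo-4-fluorobenzaldehyde
Product: 2 2-bromo-4-fluoro-5-iodobenzaldehyde
Conditions: NIS (1.2 equiv), TfOH, 0 °C to rt
Reagents that add atoms: N-iodosuccinimide, O=C1CCC(=O)N1I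
Why: Electrophilic aromatic iodination (SEAr with the NIS/TfOH superelectrophile) goes to C5, the one position that is ortho to F, para to Br and meta to CHO without being wedged between two halogens; no stereocentre is involved.

Step 2
Reactants: 2 2-bromo-4-fluoro-5-iodobenzaldehyde; 3 (R)-(-)-linalool [(3R)-3,7-dimethylocta-1,6-dien-3-ol]
Product: 4 2-bromo-4-fluoro-5-[(1E,3R)-3-hydroxy-3,7-dimethylocta-1,6-dien-1-yl]benzaldehyde
Conditions: Pd(OAc)2 (5 mol %), n-Bu4NCl, NaHCO3, DMF, 50 °C
Reagents that add atoms: none
Why: Mizoroki–Heck reaction under ligand-free conditions, where zerovalent palladium inserts into C–I and leaves C–Br alone at 50 °C, the aryl group adds to the terminal vinyl carbon of the tertiary allylic alcohol, and β-hydride elimination can only give the E-styrene; the carbinol stereocentre of linalool is untouched.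

Step 3
Reactants: 4 2-bromo-4-fluoro-5-[(1E,3R)-3-hydroxy-3,7-dimethylocta-1,6-dien-1-yl]benzaldehyde
Product: 5 2-bromo-4-fluoro-5-[(3R)-1,3,7-trihydroxy-3,7-dimethyloctyl]benzaldehyde (both epimers at the benzylic carbinol)
Conditions: Co(acac)2 (20 mol %), PhSiH3 (5 equiv), O2 (1 atm), THF, rt
Reagents that add atoms: dioxygen, O=O
Why: Mukaiyama hydration, in which a cobalt hydride transfers a hydrogen atom to each alkene to give the benzylic radical and the tertiary chain radical, each trapped by O2 and reduced by the silane to the Markovnikov alcohol; the new benzylic carbinol forms as an epimer mixture that is erased in step 6, and the (3R) centre is not touched.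

Step 4
Reactants: 5 2-bromo-4-fluoro-5-[(3R)-1,3,7-trihydroxy-3,7-dimethyloctyl]benzaldehyde
Product: 6 (2R)-7-bromo-4-hydroxy-2-(4-hydroxy-4-methylpentyl)-2-methylchromane-6-carbaldehyde (C4 epimer mixture)
Conditions: NaH (2.2 equiv), THF/DMF (0.02 M), 0 °C to rt
Reagents that add atoms: none
Why: Intramolecular SNAr (6-exo ring closure) of the tertiary alkoxide on the C–F bond activated by the para-formyl group; the bond is made at oxygen, so the tertiary carbinol carbon becomes C2 with retention (R), and the absence of a ketone at this stage rules out retro-aldol or E1cB scrambling.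

Step 5
Reactants: 6 (2R)-7-bromo-4-hydroxy-2-(4-hydroxy-4-methylpentyl)-2-methylchromane-6-carbaldehyde
Product: 7 (2R)-7-bromo-4-hydroxy-2-(4-hydroxy-4-methylpentyl)-2-methylchroman-6-yl formate (C4 epimer mixture)
Conditions: mCPBA (1.3 equiv), CH2Cl2, 0 °C to rt
Reagents that add atoms: meta-chloroperoxybenzoic acid, OOC(=O)c1cccc(Cl)c1
Why: Dakin-type Baeyer–Villiger oxidation, where the aryl group (para to the ring oxygen and not yet deactivated by a C4 ketone) migrates in the Criegee adduct to give the aryl formate; the alcohols, aryl bromide and C2 centre are inert to the peracid.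

Step 6
Reactants: 7 (2R)-7-bromo-4-hydroxy-2-(4-hydroxy-4-methylpentyl)-2-methylchroman-6-yl formate
Product: 9 (2R)-7-bromo-6-hydroxy-2-(4-hydroxy-4-methylpentyl)-2-methylchroman-4-one, via formate ketone 8 (not isolated)
Conditions: IBX (2 equiv), EtOAc, 70 °C; filter; then K2CO3 (0.1 equiv), MeOH, 0 °C
Reagents that add atoms: none
Why: IBX oxidation of the only oxidisable (secondary benzylic) alcohol to the aryl ketone with the phenol still masked, followed by base-catalysed transesterification of the labile aryl formate; brief, cold, catalytic base and a poor electron-rich phenoxide leaving group prevent retro-oxa-Michael opening, so C2 stays R.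

**Compound list**

1 | 2-bromo-4-fluorobenzaldehyde | O=Cc1ccc(F)cc1Br | starting material
2 | 2-bromo-4-fluoro-5-iodobenzaldehyde | O=Cc1cc(I)c(F)cc1Br | intermediate
3 | (R)-(-)-linalool, (3R)-3,7-dimethylocta-1,6-dien-3-ol | CC(C)=CCC[C@](O)(C)C=C | starting material
4 | 2-bromo-4-fluoro-5-[(1E,3R)-3-hydroxy-3,7-dimethylocta-1,6-dien-1-yl]benzaldehyde | CC(C)=CCC[C@](O)(C)/C=C/c1cc(C=O)c(Br)cc1F | intermediate
5 | 2-bromo-4-fluoro-5-[(3R)-1,3,7-trihydroxy-3,7-dimethyloctyl]benzaldehyde (benzylic carbinol unassigned, epimer mixture) | CC(C)(O)CCC[C@](O)(C)CC(O)c1cc(C=O)c(Br)cc1F | intermediate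
6 | (2R)-7-bromo-4-hydroxy-2-(4-hydroxy-4-methylpentyl)-2-methylchromane-6-carbaldehyde (C4 epimer mixture) | CC(C)(O)CCC[C@]1(C)CC(O)c2cc(C=O)c(Br)cc2O1 | intermediate
7 | (2R)-7-bromo-4-hydroxy-2-(4-hydroxy-4-methylpentyl)-2-methylchroman-6-yl formate (C4 epimer mixture) | CC(C)(O)CCC[C@]1(C)CC(O)c2cc(OC=O)c(Br)cc2O1 | intermediate
8 | (2R)-7-bromo-2-(4-hydroxy-4-methylpentyl)-2-methyl-4-oxochroman-6-yl formate | CC(C)(O)CCC[C@]1(C)CC(=O)c2cc(OC=O)c(Br)cc2O1 | intermediate
9 | (2R)-7-bromo-6-hydroxy-2-(4-hydroxy-4-methylpentyl)-2-methylchroman-4-one | CC(C)(O)CCC[C@]1(C)CC(=O)c2cc(O)c(Br)cc2O1 | target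

**Totals**

Total step count: 6. Longest linear sequence: 6 steps (from 1; linalool 3 enters at step 2). No protecting groups are used.

**Three steps most likely to fail, with fallbacks**

Step 3 (double hydration beside a free aryl aldehyde). Under cobalt/O2 the aldehyde may autoxidise or be partly hydrosilylated, and some benzylic ketone can form. The fallback sets out from 2: the aldehyde is masked (MeOH, cat. TsOH, 3 Å sieves) as the acetal 1-bromo-2-(dimethoxymethyl)-5-fluoro-4-iodobenzene F1. The same Heck coupling with 3 gives (1E,3R)-1-[4-bromo-5-(dimethoxymethyl)-2-fluorophenyl]-3,7-dimethylocta-1,6-dien-3-ol F2. Hydration under the step 3 conditions gives (3R)-1-[4-bromo-5-(dimethoxymethyl)-2-fluorophenyl]-3,7-dimethyloctane-1,3,7-triol F3. PPTS in wet acetone then releases the aldehyde, which comes back to the route at 5.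

Step 4 (SNAr with a secondary benzylic alkoxide and an aldehyde present). Hydride transfer from the benzylic alkoxide to the aldehyde, or intermolecular substitution, may compete with ring closure. The fallback sets out from 4 and closes the ring before the benzylic alcohol exists. Energy-transfer E-to-Z isomerisation (fac-Ir(ppy)3, blue LEDs, MeCN) gives 2-bromo-4-fluoro-5-[(1Z,3R)-3-hydroxy-3,7-dimethylocta-1,6-dien-1-yl]benzaldehyde F4. Its tertiary alkoxide (NaH, THF, 0 °C) can now reach the fluoride and closes to (2R)-7-bromo-2-methyl-2-(4-methylpent-3-en-1-yl)-2H-chromene-6-carbaldehyde F5. Double Mukaiyama hydration of F5 (benzylic radical at C4, tertiary radical in the chain) comes back to the route at 6.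

Step 5 (Dakin oxidation). Hydride rather than aryl migration would give the benzoic acid, and the acid by-product could dehydrate the 4-chromanol to a chromene. The fallback sets out from 6 and reverses the order of the last two oxidations. IBX in EtOAc first gives (2R)-7-bromo-2-(4-hydroxy-4-methylpentyl)-2-methyl-4-oxochromane-6-carbaldehyde F6, which has no acid-labile carbinol. The aldehyde-to-formate oxidation is then run with H2O2 and catalytic bis(2-nitrophenyl) diselenide, which favours aryl migration, and comes back to the route at 8.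

**Further compounds**

F1 | step 3 | 1-bromo-2-(dimethoxymethyl)-5-fluoro-4-iodobenzene | COC(OC)c1cc(I)c(F)cc1Br
F2 | step 3 | (1E,3R)-1-[4-bromo-5-(dimethoxymethyl)-2-fluorophenyl]-3,7-dimethylocta-1,6-dien-3-ol | CC(C)=CCC[C@](O)(C)/C=C/c1cc(C(OC)OC)c(Br)cc1F
F3 | step 3 | (3R)-1-[4-bromo-5-(dimethoxymethyl)-2-fluorophenyl]-3,7-dimethyloctane-1,3,7-triol | CC(C)(O)CCC[C@](O)(C)CC(O)c1cc(C(OC)OC)c(Br)cc1F
F4 | step 4 | 2-bromo-4-fluoro-5-[(1Z,3R)-3-hydroxy-3,7-dimethylocta-1,6-dien-1-yl]benzaldehyde | CC(C)=CCC[C@](O)(C)/C=C\c1cc(C=O)c(Br)cc1F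
F5 | step 4 | (2R)-7-bromo-2-methyl-2-(4-methylpent-3-en-1-yl)-2H-chromene-6-carbaldehyde | CC(C)=CCC[C@]1(C)C=Cc2cc(C=O)c(Br)cc2O1
F6 | step 5 | (2R)-7-bromo-2-(4-hydroxy-4-methylpentyl)-2-methyl-4-oxochromane-6-carbaldehyde | CC(C)(O)CCC[C@]1(C)CC(=O)c2cc(C=O)c(Br)cc2O1
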